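## Retrosynthetic overview

1. Target 35 ← allylic alcohol 34 ← PMB ether 33; the ten-membered carbocycle is the last ring formed, by an intramolecular Pd-catalysed alkyl–alkenyl Negishi coupling (C3–C4) of diiodide 31.
2. 31 ← acylation of alcohol 29 with (S)-2-methylbutanoic acid 30; 29 ← zinc Barbier union (C7–C8, sets C7 and C8, unveils the α-methylene lactone) of bromobutenolide 14 and aldehyde 27.
3. 14 ← butenolide by ring-closing metathesis (first ring) ← Z-iodoalkenyl carbinol 7 ← enantioselective alkynylation of crotonaldehyde (sets C6), then trans-hydroalumination/iodination.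
4. 27 ← hydroxyl-directed anti-vinylmagnesiation of propargylic alcohol 18 (sets the C1=C10 geometry), terminal hydroboration, oxidation.
5. Ring order: butenolide (later the α-methylene-γ-lactone) first, ten-membered ring last.

Assumption: positions are labelled by germacrane numbering (C1–C10 ring, C11–C13 lactone carbons, C14 formyl carbon, C15 acetoxymethyl carbon), and (R,R)-ProPhenol is taken to add the alkyne to the aldehyde face that gives (4S)-5 (the mirror-image ligand is used if the sense is opposite).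

## Route

Step 1
Reactants: 1 prop-2-yn-1-ol
Product: 2 tert-butyldimethyl(prop-2-yn-1-yloxy)silane
Conditions: TBSCl, imidazole, CH2Cl2, 0 °C to rt
Reagents that add atoms: tert-butyldimethylsilyl chloride, CC(C)(C)[Si](C)(C)Cl
Why: Standard silyl ether protection of the primary alcohol, leaving the alkyne C–H as the only acidic site for the zinc chemistry.

Step 2
Reactants: 2 tert-butyldimethyl(prop-2-yn-1-yloxy)silane; 3 (E)-but-2-enal
Product: 5 (4S,5E)-1-[(tert-butyldimethylsilyl)oxy]hept-5-en-2-yn-4-ol, via zinc acetylide 4 (not isolated)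
Conditions: (R,R)-ProPhenol (10 mol %), Me2Zn (3 equiv), Ph3P=O (20 mol %), toluene, 0 °C, 24 h; aq NH4Cl
Reagents that add atoms: none
Why: Zn–ProPhenol-catalysed enantioselective alkynylation (1,2-addition of zinc acetylide 4 to the enal), in which the chiral dinuclear zinc complex selects one aldehyde face and sets the carbinol centre (later C6) as S.

Step 3
Reactants: 5 (4S,5E)-1-[(tert-butyldimethylsilyl)oxy]hept-5-en-2-yn-4-ol
Product: 7 (2Z,4S,5E)-1-[(tert-butyldimethylsilyl)oxy]-2-iodohepta-2,5-dien-4-ol, via cyclic alkenylalanate 6 (not isolated)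
Conditions: NaAlH2(OCH2CH2OMe)2 (1.6 equiv), THF, 0 °C to rt; then I2 (2.5 equiv), −78 to 0 °C; aq potassium sodium tartrate
Reagents that add atoms: iodine, II
Why: Hydroxyl-directed trans-hydroalumination of the propargylic alcohol (hydride to the carbinol-side carbon, aluminium on the far carbon inside chelate 6) followed by iodinolysis with retention gives the Z-alkenyl iodide, while the silyl ether does not direct and the isolated E-alkene is inert.

Step 4
Reactants: 7 (2Z,4S,5E)-1-[(tert-butyldimethylsilyl)oxy]-2-iodohepta-2,5-dien-4-ol; 8 prop-2-enoyl chloride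
Product: 9 (2Z,4S,5E)-1-[(tert-butyldimethylsilyl)oxy]-2-iodohepta-2,5-dien-4-yl prop-2-enoate
Conditions: iPr2NEt, CH2Cl2, −20 to 0 °C
Reagents that add atoms: none
Why: Esterification of the secondary alcohol with an acid chloride, which does not involve the stereocentre.

Step 5
Reactants: 9 (2Z,4S,5E)-1-[(tert-butyldimethylsilyl)oxy]-2-iodohepta-2,5-dien-4-yl prop-2-enoate; 10 formaldehyde
Product: 11 (2Z,4S,5E)-1-[(tert-butyldimethylsilyl)oxy]-2-iodohepta-2,5-dien-4-yl 2-(hydroxymethyl)prop-2-enoate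
Conditions: 10 as 37 % aqueous solution (3 equiv), DABCO (0.5 equiv), 1,4-dioxane/H2O (1:1), rt
Reagents that add atoms: none
Why: Morita–Baylis–Hillman hydroxymethylation of the acrylate α-carbon under DABCO catalysis installs C13 as a free primary alcohol without touching the silyl ether or the stereocentre.

Step 6
Reactants: 11 (2Z,4S,5E)-1-[(tert-butyldimethylsilyl)oxy]-2-iodohepta-2,5-dien-4-yl 2-(hydroxymethyl)prop-2-enoate
Product: 12 (5S)-5-{(1Z)-3-[(tert-butyldimethylsilyl)oxy]-2-iodoprop-1-en-1-yl}-3-(hydroxymethyl)furan-2(5H)-one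
Conditions: second-generation Grubbs catalyst (H2IMes)(PCy3)Cl2Ru=CHPh (5 mol %), toluene (0.01 M), 70 °C
Reagents that add atoms: none
Why: Ring-closing metathesis between the propenyl group and the 1,1-disubstituted acrylate closes the butenolide and expels propene, while the trisubstituted iodoalkene does not engage the catalyst and C6 is untouched.

Step 7
Reactants: 12 (5S)-5-{(1Z)-3-[(tert-butyldimethylsilyl)oxy]-2-iodoprop-1-en-1-yl}-3-(hydroxymethyl)furan-2(5H)-one
Product: 13 (5S)-3-(bromomethyl)-5-{(1Z)-3-[(tert-butyldimethylsilyl)oxy]-2-iodoprop-1-en-1-yl}furan-2(5H)-one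
Conditions: CBr4, PPh3, CH2Cl2, 0 °C
Reagents that add atoms: carbon tetrabromide, BrC(Br)(Br)Br
Why: Appel bromination of the primary allylic alcohol under neutral conditions that spare the base-sensitive butenolide.

Step 8
Reactants: 13 (5S)-3-(bromomethyl)-5-{(1Z)-3-[(tert-butyldimethylsilyl)oxy]-2-iodoprop-1-en-1-yl}furan-2(5H)-one
Product: 14 (2Z)-3-[(2S)-4-(bromomethyl)-5-oxo-2,5-dihydrofuran-2-yl]-2-iodoprop-2-en-1-yl acetate
Conditions: Ac2O (5 equiv), Cu(OTf)2 (5 mol %), CH2Cl2, 0 °C to rt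
Reagents that add atoms: acetic anhydride, CC(=O)OC(C)=O
Why: Cu(OTf)2-catalysed acetolysis converts the primary silyl ether directly into the acetate (silyl-to-acyl exchange), so the final C15 acetate is in place before fragment union.

Step 9
Reactants: 15 but-3-yn-1-ol
Product: 16 (but-3-yn-1-yloxy)(tert-butyl)dimethylsilane
Conditions: TBSCl, imidazole, CH2Cl2, 0 °C to rt
Reagents that add atoms: tert-butyldimethylsilyl chloride, CC(C)(C)[Si](C)(C)Cl
Why: Silyl ether protection of the primary alcohol (the future C3 oxygen handle).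

Step 10
Reactants: 16 (but-3-yn-1-yloxy)(tert-butyl)dimethylsilane; 10 formaldehyde
Product: 18 5-[(tert-butyldimethylsilyl)oxy]pent-2-yn-1-ol, via lithium acetylide 17 (not isolated)
Conditions: n-BuLi, THF, −78 °C; then 10 as paraformaldehyde, −78 °C to rt; aq NH4Cl
Reagents that add atoms: none
Why: Acetylide formation and addition to formaldehyde (alkynyl anion hydroxymethylation) gives the propargylic alcohol that carries C14.

Step 11
Reactants: 18 5-[(tert-butyldimethylsilyl)oxy]pent-2-yn-1-ol; 19 vinylmagnesium chloride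
Product: 21 (2E)-5-[(tert-butyldimethylsilyl)oxy]-2-ethenylpent-2-en-1-ol, via magnesium chelate 20 (not isolated)
Conditions: 19 (4 equiv), CuI (10 mol %), THF, reflux, 12 h; then aq NH4Cl, 0 °C
Reagents that add atoms: none
Why: Hydroxyl-directed copper-catalysed anti-carbomagnesiation of the propargylic alkoxide puts the vinyl group on the alkoxide-side carbon and magnesium on the far carbon inside chelate 20, so after protonation the vinyl group and the C2 chain are cis, which fixes the C1=C10 geometry.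

Step 12
Reactants: 21 (2E)-5-[(tert-butyldimethylsilyl)oxy]-2-ethenylpent-2-en-1-ol
Product: 22 tert-butyl{[(3E)-4-{[(4-methoxybenzyl)oxy]methyl}hexa-3,5-dien-1-yl]oxy}dimethylsilane
Conditions: NaH, PMBCl, Bu4NI (cat.), THF/DMF, 0 °C to rt
Reagents that add atoms: 4-methoxybenzyl chloride, COc1ccc(CCl)cc1
Why: Williamson etherification of the allylic alkoxide protects the future C14 oxygen as a PMB ether orthogonal to the silyl ether.

Step 13
Reactants: 22 tert-butyl{[(3E)-4-{[(4-methoxybenzyl)oxy]methyl}hexa-3,5-dien-1-yl]oxy}dimethylsilane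
Product: 23 (3E)-4-{[(4-methoxybenzyl)oxy]methyl}hexa-3,5-dien-1-ol
Conditions: HF·pyridine, THF/pyridine, 0 °C to rt
Reagents that add atoms: none
Why: Fluoride cleavage of the primary silyl ether, to which the PMB ether and the diene are stable.

Step 14
Reactants: 23 (3E)-4-{[(4-methoxybenzyl)oxy]methyl}hexa-3,5-dien-1-ol
Product: 24 1-({[(2E)-2-ethenyl-5-iodopent-2-en-1-yl]oxy}methyl)-4-methoxybenzene
Conditions: I2, PPh3, imidazole, CH2Cl2, 0 °C
Reagents that add atoms: iodine, II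
Why: Appel-type iodination of the primary alcohol gives the homoallylic iodide under neutral conditions.

Step 15
Reactants: 24 1-({[(2E)-2-ethenyl-5-iodopent-2-en-1-yl]oxy}methyl)-4-methoxybenzene
Product: 26 (3E)-6-iodo-3-{[(4-methoxybenzyl)oxy]methyl}hex-3-en-1-ol, via alkylborane 25 (not isolated)
Conditions: 9-BBN (1.3 equiv), THF, 0 °C to rt; then aq NaOAc, 30 % H2O2, 0 °C to rt
Reagents that add atoms: hydrogen peroxide, OO
Why: Anti-Markovnikov hydroboration of the terminal vinyl group of the diene by the bulky borane (the trisubstituted alkene reacts far more slowly) and buffered oxidation give the primary alcohol at C8 without displacing the iodide.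

Step 16
Reactants: 26 (3E)-6-iodo-3-{[(4-methoxybenzyl)oxy]methyl}hex-3-en-1-ol
Product: 27 (3E)-6-iodo-3-{[(4-methoxybenzyl)oxy]methyl}hex-3-enal
Conditions: Dess–Martin periodinane, pyridine, CH2Cl2, 0 °C; used crude at once
Reagents that add atoms: none
Why: Buffered Dess–Martin oxidation gives the β,γ-unsaturated aldehyde, which is used immediately so the double bond does not move into conjugation.

Step 17
Reactants: 14 (2Z)-3-[(2S)-4-(bromomethyl)-5-oxo-2,5-dihydrofuran-2-yl]-2-iodoprop-2-en-1-yl acetate; 27 (3E)-6-iodo-3-{[(4-methoxybenzyl)oxy]methyl}hex-3-enal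
Product: 29 (4R,5S)-5-[(1Z)-3-(acetyloxy)-2-iodoprop-1-en-1-yl]-4-[(1S,3E)-1-hydroxy-6-iodo-3-{[(4-methoxybenzyl)oxy]methyl}hex-3-en-1-yl]-3-methylidenedihydrofuran-2(3H)-one, via allylzinc bromide 28 (not isolated)
Conditions: Zn dust (3 equiv), THF/sat. aq NH4Cl (2:1), 0 °C to rt
Reagents that add atoms: none
Why: Zinc Barbier allylation through a six-membered chair transition state (SE2′), in which allylzinc 28 reacts through C7 on the face anti to the C6 alkenyl group (trans lactone, C7 R) and the ring-fixed allyl geometry with the aldehyde chain equatorial gives the C8 S carbinol, while allylic transposition creates the exocyclic methylene and both iodides are inert to Zn in this aqueous medium.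

Step 18
Reactants: 29 (4R,5S)-5-[(1Z)-3-(acetyloxy)-2-iodoprop-1-en-1-yl]-4-[(1S,3E)-1-hydroxy-6-iodo-3-{[(4-methoxybenzyl)oxy]methyl}hex-3-en-1-yl]-3-methylidenedihydrofuran-2(3H)-one; 30 (2S)-2-methylbutanoic acid
Product: 31 (1S,3E)-1-[(2S,3R)-2-[(1Z)-3-(acetyloxy)-2-iodoprop-1-en-1-yl]-4-methylidene-5-oxooxolan-3-yl]-6-iodo-3-{[(4-methoxybenzyl)oxy]methyl}hex-3-en-1-yl (2S)-2-methylbutanoate
Conditions: DCC, DMAP (0.2 equiv), CH2Cl2, 0 °C to rt
Reagents that add atoms: none
Why: Steglich esterification of the C8 alcohol with the chiral-pool acid, whose stereocentre is carried in unchanged.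

Step 19
Reactants: 31 (1S,3E)-1-[(2S,3R)-2-[(1Z)-3-(acetyloxy)-2-iodoprop-1-en-1-yl]-4-methylidene-5-oxooxolan-3-yl]-6-iodo-3-{[(4-methoxybenzyl)oxy]methyl}hex-3-en-1-yl (2S)-2-methylbutanoate
Product: 33 [(3aR,4S,6E,10E,11aR)-10-[(acetyloxy)methyl]-6-{[(4-methoxybenzyl)oxy]methyl}-3-methylidene-2-oxo-2,3,3a,4,5,8,9,11a-octahydrocyclodeca[b]furan-4-yl] (2S)-2-methylbutanoate, via alkylzinc iodide 32 (not isolated)
Conditions: Zn dust (3 equiv), LiCl (1.5 equiv), THF, 25 °C; decant from Zn, then syringe-pump addition (10 h) to Pd2(dba)3 (5 mol %), SPhos (12 mol %), THF, 40 °C (final 1 mM)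
Reagents that add atoms: none
Why: Proposed new method: closure of a ten-membered carbocycle by intramolecular alkyl–alkenyl Negishi coupling is not established chemistry; LiCl-assisted Zn insertion is chemoselective for the primary C(sp3)–I bond (the alkenyl iodide, esters and enoate are inert to Zn at 25 °C), and slow addition of 32 to Pd2(dba)3/SPhos gives oxidative addition of zerovalent palladium into the Z-alkenyl iodide, intramolecular transmetalation from the tethered alkylzinc through an eleven-membered palladacycle and stereoretentive reductive elimination to the C3–C4 bond, helped by the two cis ring olefins and the trans-lactone that pre-fold the chain; the closest known reactions are intermolecular Pd-catalysed Negishi couplings of functionalised primary alkylzinc iodides with alkenyl iodides and B-alkyl Suzuki macrocyclisations.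

Step 20
Reactants: 33 [(3aR,4S,6E,10E,11aR)-10-[(acetyloxy)methyl]-6-{[(4-methoxybenzyl)oxy]methyl}-3-methylidene-2-oxo-2,3,3a,4,5,8,9,11a-octahydrocyclodeca[b]furan-4-yl] (2S)-2-methylbutanoate
Product: 34 [(3aR,4S,6E,10E,11aR)-10-[(acetyloxy)methyl]-6-(hydroxymethyl)-3-methylidene-2-oxo-2,3,3a,4,5,8,9,11a-octahydrocyclodeca[b]furan-4-yl] (2S)-2-methylbutanoate
Conditions: DDQ (1.3 equiv), CH2Cl2/pH 7 buffer (10:1), 0 °C
Reagents that add atoms: none
Why: Oxidative PMB ether cleavage by DDQ (benzylic hydride abstraction, then hydrolysis of the oxocarbenium ion) frees the C14 alcohol without touching the esters, the allylic acetate or the α-methylene lactone.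

Step 21
Reactants: 34 [(3aR,4S,6E,10E,11aR)-10-[(acetyloxy)methyl]-6-(hydroxymethyl)-3-methylidene-2-oxo-2,3,3a,4,5,8,9,11a-octahydrocyclodeca[b]furan-4-yl] (2S)-2-methylbutanoate
Product: 35 [(3aR,4S,6E,10E,11aR)-10-[(acetyloxy)methyl]-6-formyl-3-methylidene-2-oxo-2,3,3a,4,5,8,9,11a-octahydrocyclodeca[b]furan-4-yl] (2S)-2-methylbutanoate
Conditions: MnO2 (20 equiv), CH2Cl2, rt
Reagents that add atoms: none
Why: Chemoselective MnO2 oxidation of the allylic alcohol gives the enal with the formyl group trans to C2, the stable enal geometry, so the C1=C10 configuration is retained.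

## Compound list

1 | prop-2-yn-1-ol | C#CCO | starting material
2 | tert-butyldimethyl(prop-2-yn-1-yloxy)silane | C#CCO[Si](C)(C)C(C)(C)C | intermediate
3 | (E)-but-2-enal | C/C=C/C=O | starting material
4 | methyl{3-[(tert-butyldimethylsilyl)oxy]prop-1-yn-1-yl}zinc (zinc acetylide) | C[Zn]C#CCO[Si](C)(C)C(C)(C)C | intermediate (not isolated)
5 | (4S,5E)-1-[(tert-butyldimethylsilyl)oxy]hept-5-en-2-yn-4-ol | C/C=C/[C@H](O)C#CCO[Si](C)(C)C(C)(C)C | intermediate
6 | sodium bis(2-methoxyethoxy)aluminate chelate of 5 (five-membered ring Al–O–C4–C3=C2, Al on C2) | [Na+].COCCO[Al-]1(OCCOC)O[C@@H](/C=C/C)C=C1CO[Si](C)(C)C(C)(C)C | intermediate (not isolated)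
7 | (2Z,4S,5E)-1-[(tert-butyldimethylsilyl)oxy]-2-iodohepta-2,5-dien-4-ol | C/C=C/[C@H](O)/C=C(\I)CO[Si](C)(C)C(C)(C)C | intermediate
8 | prop-2-enoyl chloride | C=CC(=O)Cl | starting material
9 | (2Z,4S,5E)-1-[(tert-butyldimethylsilyl)oxy]-2-iodohepta-2,5-dien-4-yl prop-2-enoate | C/C=C/[C@H](OC(=O)C=C)/C=C(\I)CO[Si](C)(C)C(C)(C)C | intermediate
10 | formaldehyde | C=O | starting material
11 | (2Z,4S,5E)-1-[(tert-butyldimethylsilyl)oxy]-2-iodohepta-2,5-dien-4-yl 2-(hydroxymethyl)prop-2-enoate | C/C=C/[C@H](OC(=O)C(=C)CO)/C=C(\I)CO[Si](C)(C)C(C)(C)C | intermediate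
12 | (5S)-5-{(1Z)-3-[(tert-butyldimethylsilyl)oxy]-2-iodoprop-1-en-1-yl}-3-(hydroxymethyl)furan-2(5H)-one | OCC1=C[C@@H](/C=C(\I)CO[Si](C)(C)C(C)(C)C)OC1=O | intermediate
13 | (5S)-3-(bromomethyl)-5-{(1Z)-3-[(tert-butyldimethylsilyl)oxy]-2-iodoprop-1-en-1-yl}furan-2(5H)-one | BrCC1=C[C@@H](/C=C(\I)CO[Si](C)(C)C(C)(C)C)OC1=O | intermediate
14 | (2Z)-3-[(2S)-4-(bromomethyl)-5-oxo-2,5-dihydrofuran-2-yl]-2-iodoprop-2-en-1-yl acetate | BrCC1=C[C@@H](/C=C(\I)COC(C)=O)OC1=O | intermediate
15 | but-3-yn-1-ol | C#CCCO | starting material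
16 | (but-3-yn-1-yloxy)(tert-butyl)dimethylsilane | C#CCCO[Si](C)(C)C(C)(C)C | intermediate
17 | lithium 4-[(tert-butyldimethylsilyl)oxy]but-1-yn-1-ide (lithium acetylide) | [Li]C#CCCO[Si](C)(C)C(C)(C)C | intermediate (not isolated)
18 | 5-[(tert-butyldimethylsilyl)oxy]pent-2-yn-1-ol | OCC#CCCO[Si](C)(C)C(C)(C)C | intermediate
19 | vinylmagnesium chloride | C=C[Mg]Cl | starting material
20 | 3-{2-[(tert-butyldimethylsilyl)oxy]ethyl}-4-ethenyl-2,5-dihydro-1,2-oxamagnesole (magnesium chelate) | C=CC1=C(CCO[Si](C)(C)C(C)(C)C)[Mg]OC1 | intermediate (not isolated)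
21 | (2E)-5-[(tert-butyldimethylsilyl)oxy]-2-ethenylpent-2-en-1-ol (CH2OH trans to the chain, vinyl cis to it) | OC/C(C=C)=C/CCO[Si](C)(C)C(C)(C)C | intermediate
22 | tert-butyl{[(3E)-4-{[(4-methoxybenzyl)oxy]methyl}hexa-3,5-dien-1-yl]oxy}dimethylsilane | COc1ccc(COC/C(C=C)=C/CCO[Si](C)(C)C(C)(C)C)cc1 | intermediate
23 | (3E)-4-{[(4-methoxybenzyl)oxy]methyl}hexa-3,5-dien-1-ol | OCC/C=C(\C=C)COCc1ccc(OC)cc1 | intermediate
24 | 1-({[(2E)-2-ethenyl-5-iodopent-2-en-1-yl]oxy}methyl)-4-methoxybenzene | ICC/C=C(\C=C)COCc1ccc(OC)cc1 | intermediate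
25 | 9-[(3E)-6-iodo-3-{[(4-methoxybenzyl)oxy]methyl}hex-3-en-1-yl]-9-borabicyclo[3.3.1]nonane (alkylborane) | ICC/C=C(\CCB1C2CCCC1CCC2)COCc1ccc(OC)cc1 | intermediate (not isolated)
26 | (3E)-6-iodo-3-{[(4-methoxybenzyl)oxy]methyl}hex-3-en-1-ol | OCC/C(COCc1ccc(OC)cc1)=C\CCI | intermediate
27 | (3E)-6-iodo-3-{[(4-methoxybenzyl)oxy]methyl}hex-3-enal | O=CC/C(COCc1ccc(OC)cc1)=C\CCI | intermediate
28 | {[(5S)-5-[(1Z)-3-(acetyloxy)-2-iodoprop-1-en-1-yl]-2-oxo-2,5-dihydrofuran-3-yl]methyl}zinc bromide (allylzinc bromide) | Br[Zn]CC1=C[C@@H](/C=C(\I)COC(C)=O)OC1=O | intermediate (not isolated)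
29 | (4R,5S)-5-[(1Z)-3-(acetyloxy)-2-iodoprop-1-en-1-yl]-4-[(1S,3E)-1-hydroxy-6-iodo-3-{[(4-methoxybenzyl)oxy]methyl}hex-3-en-1-yl]-3-methylidenedihydrofuran-2(3H)-one | C=C1C(=O)O[C@H](/C=C(\I)COC(C)=O)[C@H]1[C@@H](O)C/C(COCc2ccc(OC)cc2)=C\CCI | intermediate
30 | (2S)-2-methylbutanoic acid | CC[C@H](C)C(=O)O | starting material
31 | (1S,3E)-1-[(2S,3R)-2-[(1Z)-3-(acetyloxy)-2-iodoprop-1-en-1-yl]-4-methylidene-5-oxooxolan-3-yl]-6-iodo-3-{[(4-methoxybenzyl)oxy]methyl}hex-3-en-1-yl (2S)-2-methylbutanoate | C=C1C(=O)O[C@H](/C=C(\I)COC(C)=O)[C@H]1[C@@H](OC(=O)[C@@H](C)CC)C/C(COCc2ccc(OC)cc2)=C\CCI | intermediate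
32 | (1S,3E)-1-[(2S,3R)-2-[(1Z)-3-(acetyloxy)-2-iodoprop-1-en-1-yl]-4-methylidene-5-oxooxolan-3-yl]-6-(iodozincio)-3-{[(4-methoxybenzyl)oxy]methyl}hex-3-en-1-yl (2S)-2-methylbutanoate (alkylzinc iodide) | C=C1C(=O)O[C@H](/C=C(\I)COC(C)=O)[C@H]1[C@@H](OC(=O)[C@@H](C)CC)C/C(COCc2ccc(OC)cc2)=C\CC[Zn]I | intermediate (not isolated)
33 | [(3aR,4S,6E,10E,11aR)-10-[(acetyloxy)methyl]-6-{[(4-methoxybenzyl)oxy]methyl}-3-methylidene-2-oxo-2,3,3a,4,5,8,9,11a-octahydrocyclodeca[b]furan-4-yl] (2S)-2-methylbutanoate | C=C1C(=O)O[C@@H]2/C=C(/COC(C)=O)CC/C=C(/COCc3ccc(OC)cc3)C[C@H](OC(=O)[C@@H](C)CC)[C@@H]12 | intermediate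
34 | [(3aR,4S,6E,10E,11aR)-10-[(acetyloxy)methyl]-6-(hydroxymethyl)-3-methylidene-2-oxo-2,3,3a,4,5,8,9,11a-octahydrocyclodeca[b]furan-4-yl] (2S)-2-methylbutanoate | C=C1C(=O)O[C@@H]2/C=C(/COC(C)=O)CC/C=C(/CO)C[C@H](OC(=O)[C@@H](C)CC)[C@@H]12 | intermediate
35 | [(3aR,4S,6E,10E,11aR)-10-[(acetyloxy)methyl]-6-formyl-3-methylidene-2-oxo-2,3,3a,4,5,8,9,11a-octahydrocyclodeca[b]furan-4-yl] (2S)-2-methylbutanoate (CNP0230988.8) | C=C1C(=O)O[C@@H]2/C=C(/COC(C)=O)CC/C=C(/C=O)C[C@H](OC(=O)[C@@H](C)CC)[C@@H]12 | target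

## Step count and risks

Total step count: 21. Longest linear sequence: 13 steps (steps 1–8 then 17–21; the branch 9–16 then 17–21 is equally long).

Steps most likely to fail:

Step 19 (the proposed new ring closure). Risks are oligomerisation, protodezincation, and loss of the allylic acetate at palladium by β-acetoxy elimination or allyl ionisation. The fallback uses known chemistry and closes the ring at C1=C10 by ring-closing olefin metathesis instead of at C3–C4. It sets out from 14 (with 1, 19 and 30) and returns to the route at 33. Vinylmagnesium chloride 19 adds to prop-2-yn-1-ol 1 (CuI, THF, reflux) through the magnesium chelate 4-ethenyl-2,5-dihydro-1,2-oxamagnesole F1 to give 2-methylidenebut-3-en-1-ol F2. NaH/PMBCl gives 1-methoxy-4-{[(2-methylidenebut-3-en-1-yl)oxy]methyl}benzene F3. 9-BBN hydroboration of the monosubstituted vinyl group, through 9-(3-{[(4-methoxybenzyl)oxy]methyl}but-3-en-1-yl)-9-borabicyclo[3.3.1]nonane F4, and H2O2/NaOAc give 3-{[(4-methoxybenzyl)oxy]methyl}but-3-en-1-ol F5, and Dess–Martin oxidation gives 3-{[(4-methoxybenzyl)oxy]methyl}but-3-enal F6. Zinc Barbier reaction of 14 (through 28) with F6 under the step 17 conditions gives (4R,5S)-5-[(1Z)-3-(acetyloxy)-2-iodoprop-1-en-1-yl]-4-[(1S)-1-hydroxy-3-{[(4-methoxybenzyl)oxy]methyl}but-3-en-1-yl]-3-methylidenedihydrofuran-2(3H)-one F7. DCC/DMAP acylation with 30 gives (1S)-1-[(2S,3R)-2-[(1Z)-3-(acetyloxy)-2-iodoprop-1-en-1-yl]-4-methylidene-5-oxooxolan-3-yl]-3-{[(4-methoxybenzyl)oxy]methyl}but-3-en-1-yl (2S)-2-methylbutanoate F8. Intermolecular Negishi coupling of the alkenyl iodide with but-3-en-1-ylzinc bromide (Pd(OAc)2, SPhos, THF, rt) gives (1S)-1-[(2R,3R)-2-[(1E)-2-[(acetyloxy)methyl]hexa-1,5-dien-1-yl]-4-methylidene-5-oxooxolan-3-yl]-3-{[(4-methoxybenzyl)oxy]methyl}but-3-en-1-yl (2S)-2-methylbutanoate F9. Ring-closing metathesis with the second-generation Hoveyda–Grubbs catalyst (H2IMes)Cl2Ru=CH(C6H4-2-OiPr) (toluene, 80 °C, 1 mM) then joins C1 and C10 with loss of ethene to give 33, the ten-membered ring favouring the ring-cis olefin.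

Step 17 (fragment union that sets C7 and C8). The main risk is erosion or reversal of the carbinol (C8) configuration with this new aldehyde. The fallback corrects the stereochemistry instead of re-tuning the allylation. It sets out from 14 and 27 and returns at 31. If the allylation delivers mainly the C8 epimer, (4R,5S)-5-[(1Z)-3-(acetyloxy)-2-iodoprop-1-en-1-yl]-4-[(1R,3E)-1-hydroxy-6-iodo-3-{[(4-methoxybenzyl)oxy]methyl}hex-3-en-1-yl]-3-methylidenedihydrofuran-2(3H)-one F10, that alcohol is esterified with 30 under Mitsunobu conditions (PPh3, DIAD, toluene, 0 °C to rt), which inverts C8 and gives 31 directly.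

Step 2 (sets the only absolute stereocentre from which C7 and C8 are relayed). Risks are a low enantiomeric excess with this small aliphatic enal or the opposite facial sense.

Further compounds
F1 | step 19 | 4-ethenyl-2,5-dihydro-1,2-oxamagnesole (magnesium chelate from 1 and 19) | C=CC1=C[Mg]OC1
F2 | step 19 | 2-methylidenebut-3-en-1-ol | C=CC(=C)CO
F3 | step 19 | 1-methoxy-4-{[(2-methylidenebut-3-en-1-yl)oxy]methyl}benzene | C=CC(=C)COCc1ccc(OC)cc1
F4 | step 19 | 9-(3-{[(4-methoxybenzyl)oxy]methyl}but-3-en-1-yl)-9-borabicyclo[3.3.1]nonane | C=C(CCB1C2CCCC1CCC2)COCc1ccc(OC)cc1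
F5 | step 19 | 3-{[(4-methoxybenzyl)oxy]methyl}but-3-en-1-ol | C=C(CCO)COCc1ccc(OC)cc1
F6 | step 19 | 3-{[(4-methoxybenzyl)oxy]methyl}but-3-enal | C=C(CC=O)COCc1ccc(OC)cc1
F7 | step 19 | (4R,5S)-5-[(1Z)-3-(acetyloxy)-2-iodoprop-1-en-1-yl]-4-[(1S)-1-hydroxy-3-{[(4-methoxybenzyl)oxy]methyl}but-3-en-1-yl]-3-methylidenedihydrofuran-2(3H)-one | C=C1C(=O)O[C@H](/C=C(\I)COC(C)=O)[C@H]1[C@@H](O)CC(=C)COCc2ccc(OC)cc2
F8 | step 19 | (1S)-1-[(2S,3R)-2-[(1Z)-3-(acetyloxy)-2-iodoprop-1-en-1-yl]-4-methylidene-5-oxooxolan-3-yl]-3-{[(4-methoxybenzyl)oxy]methyl}but-3-en-1-yl (2S)-2-methylbutanoate | C=C1C(=O)O[C@H](/C=C(\I)COC(C)=O)[C@H]1[C@@H](OC(=O)[C@@H](C)CC)CC(=C)COCc2ccc(OC)cc2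
F9 | step 19 | (1S)-1-[(2R,3R)-2-[(1E)-2-[(acetyloxy)methyl]hexa-1,5-dien-1-yl]-4-methylidene-5-oxooxolan-3-yl]-3-{[(4-methoxybenzyl)oxy]methyl}but-3-en-1-yl (2S)-2-methylbutanoate | C=C1C(=O)O[C@H](/C=C(\CCC=C)COC(C)=O)[C@H]1[C@@H](OC(=O)[C@@H](C)CC)CC(=C)COCc2ccc(OC)cc2
F10 | step 17 | (4R,5S)-5-[(1Z)-3-(acetyloxy)-2-iodoprop-1-en-1-yl]-4-[(1R,3E)-1-hydroxy-6-iodo-3-{[(4-methoxybenzyl)oxy]methyl}hex-3-en-1-yl]-3-methylidenedihydrofuran-2(3H)-one | C=C1C(=O)O[C@H](/C=C(\I)COC(C)=O)[C@H]1[C@H](O)C/C(COCc2ccc(OC)cc2)=C\CCI
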